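The route rests on cutting ring C at C4–C4a and C3–C1′. C4 carries ring A and an oxygen, and its neighbour C3 carries ring B and the C2 methylene. This 1,2-diaryl pattern is what a palladium-triggered 1,2-metalate shift of an alkenylboron ate complex delivers. In one operation ring A moves from boron to C4 and ring B is joined to C3, setting both stereocentres; the C–B bond later becomes the C4 hydroxyl. The precursor is the ate complex from 2,4-bis(benzyloxy)phenyllithium and an (E)-3-(benzyloxy)propenylboronate carrying a hindered cis-diol, coupled with a silyl-protected ring-B bromide that already contains ring D.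

Key step: step 11

Remarks on the chemistry:
- Numbering: C2, C3, C4, C4a and O1 belong to ring C; C1′ is the ring-B carbon bonded to C3. The ring B/D fragment uses chroman numbering, with bromine on C6.
- Boron ligand: with pinacol on boron, β-substituted alkenyl ate complexes tend to hand the alkenyl group directly to palladium. The boronate is therefore used as its ester with cis-1,2-dimethylacenaphthylene-1,2-diol, a spectator that leaves in step 12.
- Ring-B bromide: bromine is introduced by phenol-directed ortho-bromination of a symmetric-precursor-derived chromanol, which avoids an ipso-bromination that would compete with attack at C8.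
- Assumption: the bisphosphine antipode written in step 11 is taken to give the (1S,2R)-boronate; if a test coupling shows the opposite sense, its mirror image is used.

Step 1
Reactants: 1 2′,6′-dihydroxyacetophenone; 2 acetone
Product: 3 5-hydroxy-2,2-dimethylchroman-4-one
Conditions: pyrrolidine (0.5 equiv), toluene, reflux, water separator
Reagents that add atoms: none
Why: Kabbe condensation, in which amine-mediated crossed aldol condensation of the acetyl methyl group with acetone is followed by oxa-Michael closure of ring D, and because the two phenols are equivalent only one chromanone can form.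

Step 2
Reactants: 3 5-hydroxy-2,2-dimethylchroman-4-one
Product: 5 2,2-dimethyl-2H-chromen-5-ol, via 2,2-dimethylchroman-4,5-diol 4 (not isolated)
Conditions: NaBH4, MeOH/THF, 0 °C; then p-TsOH (cat.), toluene, 80 °C
Reagents that add atoms: none
Why: Borohydride reduction of the ketone followed by acid-catalysed dehydration of the benzylic alcohol should give the C3=C4 alkene, the only elimination product available.

Step 3
Reactants: 5 2,2-dimethyl-2H-chromen-5-ol
Product: 6 2,2-dimethyl-2H-chromen-5-yl pivalate
Conditions: t-BuCOCl, Et3N, DMAP (cat.), CH2Cl2, 0 °C → rt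
Reagents that add atoms: pivaloyl chloride, CC(C)(C)C(Cl)=O
Why: O-Acylation masks the phenol against the oxidant of the next step with an ester that resists aqueous hypochlorite and is removed by the hydride of step 5 without an extra operation.

Step 4
Reactants: 6 2,2-dimethyl-2H-chromen-5-yl pivalate
Product: 7 (3R,4R)-3,4-epoxy-2,2-dimethylchroman-5-yl pivalate
Conditions: (R,R)-N,N′-bis(3,5-di-tert-butylsalicylidene)-1,2-cyclohexanediaminomanganese chloride (4 mol%), NaOCl (aq, pH 11.3), 4-phenylpyridine N-oxide, CH2Cl2, 0 °C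
Reagents that add atoms: sodium hypochlorite, [Na+].[O-]Cl
Why: Jacobsen epoxidation, for which cis-disubstituted 2,2-dimethylchromenes are among the best substrates, and the (R,R)-catalyst is expected to deliver oxygen to the face that gives the (3R,4R)-epoxide.

Step 5
Reactants: 7 (3R,4R)-3,4-epoxy-2,2-dimethylchroman-5-yl pivalate
Product: 8 (R)-2,2-dimethylchroman-3,5-diol
Conditions: LiAlH4, THF, 0 °C
Reagents that add atoms: none
Why: Hydride opening of the epoxide at the benzylic C4, which is also remote from the gem-dimethyl group, leaves the C3–O bond and hence the (3R) configuration untouched, while the same reagent reduces off the pivalate.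

Step 6
Reactants: 8 (R)-2,2-dimethylchroman-3,5-diol
Product: 9 (R)-6-bromo-2,2-dimethylchroman-3,5-diol
Conditions: NBS (1.0 equiv), i-Pr2NH (0.1 equiv), CH2Cl2, −78 °C → 0 °C
Reagents that add atoms: N-bromosuccinimide, O=C1CCC(=O)N1Br
Why: Amine-mediated ortho-bromination of a phenol, in which the hydrogen-bonded N-bromoamine delivers bromine next to the hydroxyl, so that C6, the only free ortho position and also para to the ring-D oxygen, should be brominated in preference to C8.

Step 7
Reactants: 9 (R)-6-bromo-2,2-dimethylchroman-3,5-diol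
Product: 10 (R)-6-bromo-3,5-bis(tert-butyldimethylsilyloxy)-2,2-dimethylchroman
Conditions: TBSOTf (2.5 equiv), 2,6-lutidine, CH2Cl2, 0 °C → rt
Reagents that add atoms: tert-butyldimethylsilyl triflate, CC(C)(C)[Si](C)(C)OS(=O)(=O)C(F)(F)F
Why: Silylation with the reactive silyl triflate should cover both the hindered phenol and the neopentyl-type secondary alcohol, giving groups that survive the ate complex and leave with fluoride at the end.

Step 8
Reactants: 11 4-bromoresorcinol
Product: 12 2,4-bis(benzyloxy)-1-bromobenzene
Conditions: BnBr (2.2 equiv), K2CO3, DMF, rt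
Reagents that add atoms: benzyl bromide, BrCc1ccccc1
Why: Williamson etherification of both phenols gives ethers that tolerate the aryllithium and are later removed by neutral hydrogenolysis.

Step 9
Reactants: 13 acenaphthenequinone
Product: 14 cis-1,2-dimethyl-1,2-dihydroacenaphthylene-1,2-diol (meso)
Conditions: MeMgBr (2.5 equiv), THF, −78 °C → 0 °C; aq NH4Cl; crystallisation
Reagents that add atoms: methylmagnesium bromide, C[Mg]Br
Why: Double Grignard addition to the 1,2-diketone, in which the second methyl group should enter anti to the bulky magnesium alkoxide to give mainly the cis-diol, the only isomer able to form the cyclic boronate of step 10.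

Step 10
Reactants: 15 benzyl propargyl ether; 14 cis-1,2-dimethyl-1,2-dihydroacenaphthylene-1,2-diol
Product: 17 (E)-3-(benzyloxy)prop-1-enylboronic acid cis-1,2-dimethylacenaphthylene-1,2-diyl ester, via 2-[(E)-3-(benzyloxy)prop-1-enyl]-1,3,2-benzodioxaborole 16 (not isolated)
Conditions: catecholborane (1.1 equiv), neat, 70 °C; then 14, THF, rt
Reagents that add atoms: catecholborane, [H]B1Oc2ccccc2O1
Why: Syn hydroboration of the terminal alkyne places boron on the terminal carbon and gives the (E)-alkenylboronate, whose labile catechol ester is then exchanged for the chelating cis-diol by transesterification.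

Step 11
Reactants: 12 2,4-bis(benzyloxy)-1-bromobenzene; 17 (E)-3-(benzyloxy)prop-1-enylboronic acid cis-1,2-dimethylacenaphthylene-1,2-diyl ester; 10 (R)-6-bromo-3,5-bis(tert-butyldimethylsilyloxy)-2,2-dimethylchroman
Product: 20 (1S,2R)-1-[2,4-bis(benzyloxy)phenyl]-3-(benzyloxy)-2-[(3R)-3,5-bis(tert-butyldimethylsilyloxy)-2,2-dimethylchroman-6-yl]propylboronic acid cis-1,2-dimethylacenaphthylene-1,2-diyl ester, via 2,4-bis(benzyloxy)phenyllithium 18 (not isolated), via lithium boron ate complex 19 (not isolated)
Conditions: 12, t-BuLi (2.0 equiv per 12), Et2O, −78 °C; 17, −78 °C → rt; solvent changed to THF; 10, Pd(OAc)2 (5 mol%), (R,R)-1,1′-bis[bis(4-methoxy-3,5-dimethylphenyl)phosphino]-2,2′-bis[(S)-α-(dimethylamino)benzyl]ferrocene (6 mol%), KOSO2CF3 (2 equiv), 60 °C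
Reagents that add atoms: none
Why: The aryllithium adds to boron to give the four-coordinate ate complex, while Pd(OAc)2 and the bisphosphine give zerovalent palladium that inserts into the C–Br bond of 10, and KOSO2CF3 strips bromide so that the cationic aryl–palladium (divalent) can bind the alkene of 19. Ring A then shifts from boron to C4 on the face opposite to palladium, forming C4–C4a while palladium takes C3, and reductive elimination with retention forms C3–C1′. The closest known reaction type is the enantioselective conjunctive cross-coupling of β-substituted alkenylboron ate complexes that carry this hindered diol, here applied with an aryl bromide and a triflate salt as halide scavenger. The step forms two bonds and closes no ring. C3 and C4 are set together: the chiral bisphosphine chooses the alkene face and so the absolute configuration, and the (E)-geometry combined with the anti relationship of migrating aryl and palladium fixes the relative configuration that becomes the trans C3/C4 pair. The step needs the metalate shift to outrun direct alkenyl transfer to palladium and β-elimination towards C2, which the bulky rigid diol on boron and the chelating bisphosphine are chosen to secure.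

Step 12
Reactants: 20 the boronic ester of step 11
Product: 21 (1S,2R)-1-[2,4-bis(benzyloxy)phenyl]-3-(benzyloxy)-2-[(3R)-3,5-bis(tert-butyldimethylsilyloxy)-2,2-dimethylchroman-6-yl]propan-1-ol
Conditions: NaBO3·4H2O, THF/H2O (1:1), rt
Reagents that add atoms: sodium perborate, [Na+].[O-]OB=O
Why: Oxidation of the secondary boronic ester by peroxide addition to boron and 1,2-shift of carbon to oxygen proceeds with retention, and the mild perborate is chosen so that the hindered aryl silyl ether should survive.

Step 13
Reactants: 21 the benzylic alcohol of step 12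
Product: 22 (1S,2R)-2-[(3R)-3,5-bis(tert-butyldimethylsilyloxy)-2,2-dimethylchroman-6-yl]-1-(2,4-dihydroxyphenyl)propane-1,3-diol
Conditions: H2 (1 atm), Pd/C (10 wt%), EtOAc, rt
Reagents that add atoms: none
Why: Hydrogenolysis of the two aryl benzyl ethers and the primary benzyl ether in a neutral aprotic solvent should leave the silyl ethers intact and, without acid to ionise it, the secondary benzylic hydroxyl as well.

Step 14
Reactants: 22 the tetraol of step 13
Product: 23 (3R,4S)-3-[(3R)-3,5-bis(tert-butyldimethylsilyloxy)-2,2-dimethylchroman-6-yl]chroman-4,7-diol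
Conditions: PPh3, DIAD, THF, 0 °C → rt
Reagents that add atoms: none
Why: Mitsunobu etherification, in which the primary alcohol is activated in preference to the hindered secondary one and is displaced by the ortho phenol of ring A in a six-membered closure that forms O1–C2 without touching either stereocentre.

Step 15
Reactants: 23 the bis-silyl ether of step 14
Product: 24 (3R,4S)-3-[(3R)-3,5-dihydroxy-2,2-dimethylchroman-6-yl]chroman-4,7-diol (CNP0271781.1)
Conditions: n-Bu4NF (4 equiv), THF, 0 °C → rt; pH 7 buffer
Reagents that add atoms: none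
Why: Fluoride-mediated desilylation removes both silyl ethers without acid, which matters because the ring-B phenol next to C3 would otherwise be prone to cyclise onto the C4 benzylic position.

Compound list
1 | 2′,6′-dihydroxyacetophenone | CC(=O)c1c(O)cccc1O | starting material
2 | acetone | CC(C)=O | starting material
3 | 5-hydroxy-2,2-dimethylchroman-4-one | CC1(C)CC(=O)c2c(O)cccc2O1 | intermediate
4 | 2,2-dimethylchroman-4,5-diol (racemic, not isolated) | CC1(C)CC(O)c2c(O)cccc2O1 | intermediate
5 | 2,2-dimethyl-2H-chromen-5-ol | CC1(C)C=Cc2c(O)cccc2O1 | intermediate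
6 | 2,2-dimethyl-2H-chromen-5-yl pivalate | CC1(C)C=Cc2c(OC(=O)C(C)(C)C)cccc2O1 | intermediate
7 | (3R,4R)-3,4-epoxy-2,2-dimethylchroman-5-yl pivalate | CC1(C)Oc2cccc(OC(=O)C(C)(C)C)c2[C@H]2O[C@@H]12 | intermediate
8 | (R)-2,2-dimethylchroman-3,5-diol | CC1(C)Oc2cccc(O)c2C[C@H]1O | intermediate
9 | (R)-6-bromo-2,2-dimethylchroman-3,5-diol | CC1(C)Oc2ccc(Br)c(O)c2C[C@H]1O | intermediate
10 | (R)-6-bromo-3,5-bis(tert-butyldimethylsilyloxy)-2,2-dimethylchroman (ring-B bromide) | CC1(C)Oc2ccc(Br)c(O[Si](C)(C)C(C)(C)C)c2C[C@H]1O[Si](C)(C)C(C)(C)C | intermediate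
11 | 4-bromoresorcinol | Oc1ccc(Br)c(O)c1 | starting material
12 | 2,4-bis(benzyloxy)-1-bromobenzene | Brc1ccc(OCc2ccccc2)cc1OCc1ccccc1 | intermediate
13 | acenaphthenequinone | O=C1C(=O)c2cccc3cccc1c23 | starting material
14 | cis-1,2-dimethyl-1,2-dihydroacenaphthylene-1,2-diol (meso) | C[C@@]1(O)c2cccc3cccc(c23)[C@]1(C)O | intermediate
15 | benzyl propargyl ether | C#CCOCc1ccccc1 | starting material
16 | 2-[(E)-3-(benzyloxy)prop-1-enyl]-1,3,2-benzodioxaborole (not isolated) | B1(/C=C/COCc2ccccc2)Oc2ccccc2O1 | intermediate
17 | (E)-3-(benzyloxy)prop-1-enylboronic acid cis-1,2-dimethylacenaphthylene-1,2-diyl ester | C[C@@]12c3cccc4cccc(c34)[C@]1(C)OB(/C=C/COCc1ccccc1)O2 | intermediate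
18 | 2,4-bis(benzyloxy)phenyllithium (not isolated) | [Li]c1ccc(OCc2ccccc2)cc1OCc1ccccc1 | intermediate
19 | lithium [2,4-bis(benzyloxy)phenyl][(E)-3-(benzyloxy)prop-1-enyl]borate of diol 14 (ate complex, configuration at boron undefined, not isolated) | [Li+].C[C@@]12c3cccc4cccc(c34)[C@]1(C)O[B-](/C=C/COCc1ccccc1)(c1ccc(OCc3ccccc3)cc1OCc1ccccc1)O2 | intermediate
20 | (1S,2R)-1-[2,4-bis(benzyloxy)phenyl]-3-(benzyloxy)-2-[(3R)-3,5-bis(tert-butyldimethylsilyloxy)-2,2-dimethylchroman-6-yl]propylboronic acid cis-1,2-dimethylacenaphthylene-1,2-diyl ester | CC1(C)Oc2ccc([C@H](COCc3ccccc3)[C@H](B3O[C@]4(C)c5cccc6cccc(c56)[C@]4(C)O3)c3ccc(OCc4ccccc4)cc3OCc3ccccc3)c(O[Si](C)(C)C(C)(C)C)c2C[C@H]1O[Si](C)(C)C(C)(C)C | intermediate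
21 | (1S,2R)-1-[2,4-bis(benzyloxy)phenyl]-3-(benzyloxy)-2-[(3R)-3,5-bis(tert-butyldimethylsilyloxy)-2,2-dimethylchroman-6-yl]propan-1-ol | CC1(C)Oc2ccc([C@H](COCc3ccccc3)[C@H](O)c3ccc(OCc4ccccc4)cc3OCc3ccccc3)c(O[Si](C)(C)C(C)(C)C)c2C[C@H]1O[Si](C)(C)C(C)(C)C | intermediate
22 | (1S,2R)-2-[(3R)-3,5-bis(tert-butyldimethylsilyloxy)-2,2-dimethylchroman-6-yl]-1-(2,4-dihydroxyphenyl)propane-1,3-diol | CC1(C)Oc2ccc([C@H](CO)[C@H](O)c3ccc(O)cc3O)c(O[Si](C)(C)C(C)(C)C)c2C[C@H]1O[Si](C)(C)C(C)(C)C | intermediate
23 | (3R,4S)-3-[(3R)-3,5-bis(tert-butyldimethylsilyloxy)-2,2-dimethylchroman-6-yl]chroman-4,7-diol | CC1(C)Oc2ccc([C@@H]3COc4cc(O)ccc4[C@H]3O)c(O[Si](C)(C)C(C)(C)C)c2C[C@H]1O[Si](C)(C)C(C)(C)C | intermediate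
24 | (3R,4S)-3-[(3R)-3,5-dihydroxy-2,2-dimethylchroman-6-yl]chroman-4,7-diol (CNP0271781.1) | CC1(C)Oc2ccc([C@@H]3COc4cc(O)ccc4[C@H]3O)c(O)c2C[C@H]1O | target

Total step count: 15. Longest linear sequence: 12 steps (steps 1–7, then 11–15).

Steps most likely to fail

Step 11. The ate complex may transfer its alkenyl group directly to palladium instead of undergoing the metalate shift. Oxidative addition into the electron-rich, ortho-silyloxy bromide may be slow. The alkylpalladium may lose hydride or benzyloxide from C2. Facial selection may be weak. The fallback replaces the coupling by an auxiliary-controlled syn aldol reaction and sets out from 10. Palladium-catalysed coupling of 10 with BrZnCH2CO2t-Bu (Pd(dba)2, P(t-Bu)3, THF) should give tert-butyl 2-[(3R)-3,5-bis(tert-butyldimethylsilyloxy)-2,2-dimethylchroman-6-yl]acetate F1. Cleavage of the tert-butyl ester with TMSOTf and 2,6-lutidine gives the arylacetic acid F2, and its mixed pivalic anhydride acylates lithiated (S)-4-benzyloxazolidin-2-one to give the N-arylacetyl oxazolidinone F3. Enolisation with Bu2BOTf and i-Pr2NEt and addition of commercial 2,4-bis(benzyloxy)benzaldehyde at −78 °C should give the syn aldol adduct F4; the (Z)-boron enolate reacts through a chair transition state on the face left open by the benzyl group, which corresponds to the (1S,2R) arrangement needed. LiBH4 removes the auxiliary to give the 1,3-diol F5, and hydrogenolysis over Pd/C brings the material back to the route at 22.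

Step 6. Bromine may enter at C8, para to the phenol, or twice. The fallback fixes the position by directed ortho-metalation and sets out from 8. Treatment with MOMCl and i-Pr2NEt gives (R)-3,5-bis(methoxymethoxy)-2,2-dimethylchroman F6. n-BuLi with TMEDA in Et2O at 0 °C should lithiate C6, the only free position next to the aryl methoxymethyl ether, and BrCF2CF2Br then gives (R)-6-bromo-3,5-bis(methoxymethoxy)-2,2-dimethylchroman F7. HCl in MeOH removes both acetals and returns the material to the route at 9.

Step 13. The doubly activated benzylic C4 hydroxyl may be lost by hydrogenolysis or by ionisation on the catalyst surface. The fallback changes the order so that no benzylic alcohol is present during hydrogenolysis, and sets out from 20. Hydrogenolysis of 20 (H2, Pd/C, EtOAc) should give the phenolic boronate triol F8, since the carbon–boron bond is inert under these conditions. Mitsunobu closure (PPh3, DIAD) gives the chroman-4-ylboronic ester F9. Oxidation with NaBO3·4H2O, again with retention, returns the material to the route at 23.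

Further compounds
F1 | step 11 | tert-butyl 2-[(3R)-3,5-bis(tert-butyldimethylsilyloxy)-2,2-dimethylchroman-6-yl]acetate | CC1(C)Oc2ccc(CC(=O)OC(C)(C)C)c(O[Si](C)(C)C(C)(C)C)c2C[C@H]1O[Si](C)(C)C(C)(C)C
F2 | step 11 | 2-[(3R)-3,5-bis(tert-butyldimethylsilyloxy)-2,2-dimethylchroman-6-yl]acetic acid | CC1(C)Oc2ccc(CC(=O)O)c(O[Si](C)(C)C(C)(C)C)c2C[C@H]1O[Si](C)(C)C(C)(C)C
F3 | step 11 | (S)-4-benzyl-3-{2-[(3R)-3,5-bis(tert-butyldimethylsilyloxy)-2,2-dimethylchroman-6-yl]acetyl}oxazolidin-2-one | CC1(C)Oc2ccc(CC(=O)N3C(=O)OC[C@@H]3Cc3ccccc3)c(O[Si](C)(C)C(C)(C)C)c2C[C@H]1O[Si](C)(C)C(C)(C)C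
F4 | step 11 | syn aldol adduct of F3 with 2,4-bis(benzyloxy)benzaldehyde | CC1(C)Oc2ccc([C@H](C(=O)N3C(=O)OC[C@@H]3Cc3ccccc3)[C@H](O)c3ccc(OCc4ccccc4)cc3OCc3ccccc3)c(O[Si](C)(C)C(C)(C)C)c2C[C@H]1O[Si](C)(C)C(C)(C)C
F5 | step 11 | (1S,2R)-1-[2,4-bis(benzyloxy)phenyl]-2-[(3R)-3,5-bis(tert-butyldimethylsilyloxy)-2,2-dimethylchroman-6-yl]propane-1,3-diol | CC1(C)Oc2ccc([C@H](CO)[C@H](O)c3ccc(OCc4ccccc4)cc3OCc3ccccc3)c(O[Si](C)(C)C(C)(C)C)c2C[C@H]1O[Si](C)(C)C(C)(C)C
F6 | step 6 | (R)-3,5-bis(methoxymethoxy)-2,2-dimethylchroman | CC1(C)Oc2cccc(OCOC)c2C[C@H]1OCOC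
F7 | step 6 | (R)-6-bromo-3,5-bis(methoxymethoxy)-2,2-dimethylchroman | CC1(C)Oc2ccc(Br)c(OCOC)c2C[C@H]1OCOC
F8 | step 13 | (1S,2R)-2-[(3R)-3,5-bis(tert-butyldimethylsilyloxy)-2,2-dimethylchroman-6-yl]-1-(2,4-dihydroxyphenyl)-3-hydroxypropylboronic acid cis-1,2-dimethylacenaphthylene-1,2-diyl ester | CC1(C)Oc2ccc([C@H](CO)[C@H](B3O[C@]4(C)c5cccc6cccc(c56)[C@]4(C)O3)c3ccc(O)cc3O)c(O[Si](C)(C)C(C)(C)C)c2C[C@H]1O[Si](C)(C)C(C)(C)C
F9 | step 13 | (3R,4S)-3-[(3R)-3,5-bis(tert-butyldimethylsilyloxy)-2,2-dimethylchroman-6-yl]-7-hydroxychroman-4-ylboronic acid cis-1,2-dimethylacenaphthylene-1,2-diyl ester | CC1(C)Oc2ccc([C@@H]3COc4cc(O)ccc4[C@H]3B3O[C@]4(C)c5cccc6cccc(c56)[C@]4(C)O3)c(O[Si](C)(C)C(C)(C)C)c2C[C@H]1O[Si](C)(C)C(C)(C)C
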